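The readings stem from a simulated flask on assumed constants, noise included.

In a one-step world electrophile would pass straight into target, and the two readings would add up to the whole charge. Gamma says otherwise: at 2.50 h they hold 66.9 %, so part of the electrophile sits in an unseen pool.

| setting | gamma | teal | ochre |
|---|---|---|---|
| electrophile | 0.76 M | 0.76 M | 0.76 M |
| nucleophile | 1.5 M | 0.800 M | 1.20 M |
| remark | run made earlier |  |  |
| time |  | 20 h | 20 h |

- gamma (time / h: electrophile / %, target / %): 1.00: 45.5, 24.4; 2.50: 27.3, 39.6; 6.00: 19.2, 55.5; 15.0: 9.9, 68.7

(readings scatter by 1 percentage point)

- part of the electrophile that has reacted at the end, teal
- part of the electrophile that has reacted at the end, ochre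
- what raising the concentration of nucleophile from its lowest to its highest value here does to the part of the electrophile that has reacted (changes below 5 percentage points count as none) (no change / it rises / it falls)

- the numbers in the tables scatter by 1 percentage point (one standard deviation)
- what has gone from electrophile into another species counts as reacted, even if it can come back

We keep the books on the electrophile, taking nucleophile as the limiting reagent. First comes the price of a target. In gamma, the hourly target gain over [electrophile] falls from 0.278 /h in the first interval to 0.101 /h in the last, steeper than one nucleophile per target can explain. So we price each target at two nucleophiles, which is an inference.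

In teal, then, 52.6 % of the charge can reach target: this is the target ceiling, charged nucleophile over twice the charged electrophile. We assume teal reaches it by 20 h and enter the remaining 47.4 % in the pool. Gamma at 2.50 h reads 45.2 % of the non-target part as free electrophile, a reading with its scatter. We reckon just this remainder: 21.4 % free, so 78.6 % reacted. Ochre has a ceiling of 78.9 % and comes to 90.5 %, a rise of 12 percentage points, above the margin.

The forecast stands below us, with 55 % for teal, 75 % for ochre and it rises, in its words: “So nucleophile becomes limiting”.

Teal gives 78.1 % and ochre 87.7 %, so it rises by 9.6 points, under this scheme:

    nucleophile + acid set free ⇌ protonated nucleophile, settled at all times (K = 6400 /M)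
    electrophile + nucleophile → acid set free + target (k = 0.00490 /M/min)
    electrophile ⇌ dormant form (K = 1.00, k = 0.0120 /min)
    electrophile + target → side product (k = 7.50 × 10⁻⁴ /M/min)

In teal at 20.0 h, electrophile at 21.9 % and dormant form at 22.4 % stand level. Each side product holds two electrophiles, one of them come through target, so teal's target plus half of its side product makes 49.1 %, against the ceiling of 52.6 %, with 6.8 % of the nucleophile left. The neighbour flask, teal with 1.9 M of electrophile, reckons to 21.1 % by the same formula, but its target and half of its side product make 21.5 %, slightly more than that figure, so there the reckoned ceiling is no strict limit, with acid set free standing unbound at 0.0196 M.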